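A direct plan would acylate 6-bromo-1H-indole A1 at C3 with oxalyl chloride to 2-(6-bromo-1H-indol-3-yl)-2-oxoacetyl chloride A2, reduce A2 to 2-(6-bromo-1H-indol-3-yl)-2-oxoacetaldehyde A3, and condense A3 with 6-bromo-1H-indole-3-carbaldehyde A4 and an ammonia source to the imidazole (Debus–Radziszewski).
Its weakest steps would be:
- the reduction of the α-keto acyl chloride A2 to the glyoxal A3: a moisture-sensitive solid would have to be reduced once only, and the product would hydrate and oligomerise;
- the three-component imidazole condensation: the glyoxal A3 would self-condense to a 2-acylimidazole and the vinylogous-amide aldehyde A4 would be a sluggish electrophile, so slow addition and excess A4 would be needed;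
- the C3 acylation of A1 with isolation of A2: it would add an air-sensitive operation that closes no ring of the target.

The route disconnects both indole pyrrole rings instead of the imidazole: the N1–C2 and C3–C3a bonds of each 6-bromoindole are cut, which leaves a 2,4-dialkynylimidazole whose alkyne carbons become indole C3 and C2. The feature exploited is that imidazole C2 and C4 each carry the same indol-3-yl group, so one two-directional Larock heteroannulation with 5-bromo-2-iodoaniline forms four bonds and both rings at once and fixes bromine at C6 through the aniline. The imidazole is bought intact, so no glyoxal is made or reduced and no ammonia condensation with its self-condensation channel is run.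

Key step: step 3

Assumption: 1, 3 and 6 are taken as commercial; protection of 1 on either ring nitrogen would lead to the same target, because the two imidazole nitrogens become equivalent by tautomerism once the group is removed.

**Step 1**
Reactants: 1 2,4-dibromo-1H-imidazole
Product: 2 2,4-dibromo-1-{[2-(trimethylsilyl)ethoxy]methyl}-1H-imidazole
Conditions: NaH (1.1 equiv), THF, 0 °C; SEMCl (1.05 equiv), 0 °C to rt
Reagents that add atoms: 2-(trimethylsilyl)ethoxymethyl chloride (SEMCl), C[Si](C)(C)CCOCCl
Why: N-Alkylation of the sodium imidazolide by an alkoxymethyl chloride (SN2), directed by sterics to the nitrogen remote from the C4 bromine; an isomer alkylated on the other nitrogen would be removed by chromatography and would in any case lead to the same target.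

**Step 2**
Reactants: 2 2,4-dibromo-1-{[2-(trimethylsilyl)ethoxy]methyl}-1H-imidazole; 3 (triethylsilyl)acetylene
Product: 5 2,4-bis[(triethylsilyl)ethynyl]-1-{[2-(trimethylsilyl)ethoxy]methyl}-1H-imidazole, via C2-monoalkyne 4 (not isolated)
Conditions: 3 (3 equiv), PdCl2(PPh3)2 (5 mol %), CuI (10 mol %), Et3N/DMF, 80 °C
Reagents that add atoms: none
Why: Two-fold Sonogashira coupling in which the C2–Br bond between the two nitrogens should react first (giving 4) and the electron-withdrawing alkynyl group then assists the slower coupling at C4–Br, while the SiEt3 cap keeps each alkyne from coupling twice and resists the amine base.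

**Step 3**
Reactants: 5 2,4-bis[(triethylsilyl)ethynyl]-1-{[2-(trimethylsilyl)ethoxy]methyl}-1H-imidazole; 6 5-bromo-2-iodoaniline
Product: 9 2,4-bis[6-bromo-2-(triethylsilyl)-1H-indol-3-yl]-1-{[2-(trimethylsilyl)ethoxy]methyl}-1H-imidazole, via C4-mono-indole 7 (not isolated), via C2-mono-indole 8 (not isolated)
Conditions: 6 (2.4 equiv), Pd(OAc)2 (10 mol %), LiCl (2 equiv), Na2CO3 (6 equiv), degassed DMF, 100 °C
Reagents that add atoms: none
Why: Two-fold Larock heteroannulation: zerovalent palladium formed in situ from Pd(OAc)2 inserts into the C–I bond of 6, the arylpalladium iodide adds syn across one silylalkyne of 5 with the aryl carbon bonding to the imidazole-bearing alkyne carbon and palladium to the SiEt3-bearing carbon, the aniline nitrogen displaces halide to give a six-membered azapalladacycle, and C–N reductive elimination releases the 2-silylindole; the cycle then repeats at the second alkyne of 7 or 8. The closest known reaction type is the Larock indole synthesis of o-iodoanilines with aryl- or heteroaryl-substituted silylalkynes, which places silicon at C2. Each of the two pyrrole rings is closed as a formal [3+2] annulation, C3–C3a by intermolecular carbopalladation and N1–C2 by reductive elimination from the palladacycle, so four bonds and two rings should form in one operation on an imidazole that is already complete. No stereocentre is formed. The step needs C–I over C–Br chemoselectivity, which the phosphine-free Pd(OAc)2/LiCl system should secure because aryl bromides add to ligand-poor zerovalent palladium far more slowly than the ortho-amino aryl iodide, and it needs silicon-at-C2 regioselectivity, which the bulk of SiEt3 should secure; the bromine of 6, meta to nitrogen and para to iodine, ends at indole C6. SEM blocks N1 of the imidazole and N3 is flanked by both substituents, which should keep the azole from sequestering the catalyst.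

**Step 4**
Reactants: 9 2,4-bis[6-bromo-2-(triethylsilyl)-1H-indol-3-yl]-1-{[2-(trimethylsilyl)ethoxy]methyl}-1H-imidazole
Product: 11 nortopsentin A [2,4-bis(6-bromo-1H-indol-3-yl)-1H-imidazole], via N-SEM nortopsentin A 10 (not isolated)
Conditions: 3 M HCl, EtOH/H2O, 80 °C; then aq. NaHCO3
Reagents that add atoms: none
Why: Acidic global deprotection in which ipso-protodesilylation should first free C2 of both indoles (giving 10) and acidolysis of the N,O-acetal then removes the SEM group as formaldehyde and 2-(trimethylsilyl)ethanol, the protonated imidazole deactivating the indoles toward the released formaldehyde; the aryl bromides are inert and the product is achiral.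

**Compound list**
1 | 2,4-dibromo-1H-imidazole | Brc1c[nH]c(Br)n1 | starting material
2 | 2,4-dibromo-1-{[2-(trimethylsilyl)ethoxy]methyl}-1H-imidazole | C[Si](C)(C)CCOCn1cc(Br)nc1Br | intermediate
3 | (triethylsilyl)acetylene | CC[Si](CC)(CC)C#C | starting material
4 | 4-bromo-2-[(triethylsilyl)ethynyl]-1-{[2-(trimethylsilyl)ethoxy]methyl}-1H-imidazole (not isolated) | CC[Si](CC)(CC)C#Cc1nc(Br)cn1COCC[Si](C)(C)C | intermediate
5 | 2,4-bis[(triethylsilyl)ethynyl]-1-{[2-(trimethylsilyl)ethoxy]methyl}-1H-imidazole | CC[Si](CC)(CC)C#Cc1cn(COCC[Si](C)(C)C)c(C#C[Si](CC)(CC)CC)n1 | intermediate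
6 | 5-bromo-2-iodoaniline | Nc1cc(Br)ccc1I | starting material
7 | 4-[6-bromo-2-(triethylsilyl)-1H-indol-3-yl]-2-[(triethylsilyl)ethynyl]-1-{[2-(trimethylsilyl)ethoxy]methyl}-1H-imidazole (not isolated) | CC[Si](CC)(CC)C#Cc1nc(-c2c([Si](CC)(CC)CC)[nH]c3cc(Br)ccc23)cn1COCC[Si](C)(C)C | intermediate
8 | 2-[6-bromo-2-(triethylsilyl)-1H-indol-3-yl]-4-[(triethylsilyl)ethynyl]-1-{[2-(trimethylsilyl)ethoxy]methyl}-1H-imidazole (not isolated) | CC[Si](CC)(CC)C#Cc1cn(COCC[Si](C)(C)C)c(-c2c([Si](CC)(CC)CC)[nH]c3cc(Br)ccc23)n1 | intermediate
9 | 2,4-bis[6-bromo-2-(triethylsilyl)-1H-indol-3-yl]-1-{[2-(trimethylsilyl)ethoxy]methyl}-1H-imidazole | CC[Si](CC)(CC)c1[nH]c2cc(Br)ccc2c1-c1cn(COCC[Si](C)(C)C)c(-c2c([Si](CC)(CC)CC)[nH]c3cc(Br)ccc23)n1 | intermediate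
10 | 2,4-bis(6-bromo-1H-indol-3-yl)-1-{[2-(trimethylsilyl)ethoxy]methyl}-1H-imidazole (not isolated) | C[Si](C)(C)CCOCn1cc(-c2c[nH]c3cc(Br)ccc23)nc1-c1c[nH]c2cc(Br)ccc12 | intermediate
11 | nortopsentin A, 2,4-bis(6-bromo-1H-indol-3-yl)-1H-imidazole (achiral) | Brc1ccc2c(-c3c[nH]c(-c4c[nH]c5cc(Br)ccc45)n3)c[nH]c2c1 | target

**Step count and risks**
Total step count: 4. Longest linear sequence: 4 steps (1 → 2 → 5 → 9 → 11).

Steps most likely to fail:

1. Step 3 (double heteroannulation). What may go wrong: oxidative addition of zerovalent palladium into the C–Br bonds of 6 or of the product with chain growth, arrest after the first annulation, or alkyne insertion in the reverse orientation. Fallback, setting out from 2 and coming back at 10: the indoles would be brought in preformed by cross-coupling. 6-Bromo-1H-indole F1 would be N-silylated (NaH, i-Pr3SiCl, THF) to 6-bromo-1-(triisopropylsilyl)-1H-indole F2. C–H borylation at C3 ([Ir(OMe)(cod)]2, 4,4'-di-tert-butyl-2,2'-bipyridine, B2pin2, THF, 60 °C) would give 6-bromo-3-(4,4,5,5-tetramethyl-1,3,2-dioxaborolan-2-yl)-1-(triisopropylsilyl)-1H-indole F3. Two equivalents of F3 would be joined to 2 by a double Suzuki–Miyaura coupling (Pd(PPh3)4, aq. Na2CO3, DME, 80 °C), the azole C–Br bonds being expected to react before the bromine on the electron-rich silylindole, to give 2,4-bis[6-bromo-1-(triisopropylsilyl)-1H-indol-3-yl]-1-{[2-(trimethylsilyl)ethoxy]methyl}-1H-imidazole F4. TBAF in THF at 0 °C would then remove the two N-silyl groups and give 10, which would be carried through the acid stage of step 4.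

2. Step 2 (double Sonogashira coupling). What may go wrong: slow oxidative addition at the electron-rich C4–Br bond, so that the reaction stalls at 4 while copper-mediated alkyne homocoupling consumes 3. Fallback, setting out from 3 and coming back at 5: the C4 alkyne would be attached to an iodide and C2 functionalised by directed lithiation. 4-Iodo-1H-imidazole F5 would be protected (NaH, SEMCl, THF) as 4-iodo-1-{[2-(trimethylsilyl)ethoxy]methyl}-1H-imidazole F6 and coupled with 3 at room temperature (PdCl2(PPh3)2, CuI, Et3N) to 4-[(triethylsilyl)ethynyl]-1-{[2-(trimethylsilyl)ethoxy]methyl}-1H-imidazole F7. Lithiation at C2 (n-BuLi, THF, −78 °C) and quenching with I2 would give 2-iodo-4-[(triethylsilyl)ethynyl]-1-{[2-(trimethylsilyl)ethoxy]methyl}-1H-imidazole F8, and a second Sonogashira coupling with 3 at the reactive C2–I bond would give 5.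

3. Step 4 (global deprotection). What may go wrong: capture of the formaldehyde set free from the SEM group by indole C2 or N1, or stalling at the N-hydroxymethyl stage, while the C–Si bonds are cleaved as planned. Fallback, setting out from 1 and coming back at 11: the ring nitrogen would carry a group that releases no carbon electrophile. 1 would be sulfamoylated (Me2NSO2Cl, Et3N, CH2Cl2) to 2,4-dibromo-N,N-dimethyl-1H-imidazole-1-sulfonamide F9. The conditions of step 2 would give N,N-dimethyl-2,4-bis[(triethylsilyl)ethynyl]-1H-imidazole-1-sulfonamide F10, and those of step 3 would give 2,4-bis[6-bromo-2-(triethylsilyl)-1H-indol-3-yl]-N,N-dimethyl-1H-imidazole-1-sulfonamide F11. Heating F11 in aq. HCl/EtOH would cleave the sulfamoyl group as dimethylsulfamic acid together with both silyl groups and give 11.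

**Further compounds**
F1 | step 3 | 6-bromo-1H-indole | Brc1ccc2cc[nH]c2c1
F2 | step 3 | 6-bromo-1-(triisopropylsilyl)-1H-indole | CC(C)[Si](C(C)C)(C(C)C)n1ccc2ccc(Br)cc21
F3 | step 3 | 6-bromo-3-(4,4,5,5-tetramethyl-1,3,2-dioxaborolan-2-yl)-1-(triisopropylsilyl)-1H-indole | CC(C)[Si](C(C)C)(C(C)C)n1cc(B2OC(C)(C)C(C)(C)O2)c2ccc(Br)cc21
F4 | step 3 | 2,4-bis[6-bromo-1-(triisopropylsilyl)-1H-indol-3-yl]-1-{[2-(trimethylsilyl)ethoxy]methyl}-1H-imidazole | C[Si](C)(C)CCOCn1cc(-c2cn([Si](C(C)C)(C(C)C)C(C)C)c3cc(Br)ccc23)nc1-c1cn([Si](C(C)C)(C(C)C)C(C)C)c2cc(Br)ccc12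
F5 | step 2 | 4-iodo-1H-imidazole | Ic1c[nH]cn1
F6 | step 2 | 4-iodo-1-{[2-(trimethylsilyl)ethoxy]methyl}-1H-imidazole | C[Si](C)(C)CCOCn1cnc(I)c1
F7 | step 2 | 4-[(triethylsilyl)ethynyl]-1-{[2-(trimethylsilyl)ethoxy]methyl}-1H-imidazole | CC[Si](CC)(CC)C#Cc1cn(COCC[Si](C)(C)C)cn1
F8 | step 2 | 2-iodo-4-[(triethylsilyl)ethynyl]-1-{[2-(trimethylsilyl)ethoxy]methyl}-1H-imidazole | CC[Si](CC)(CC)C#Cc1cn(COCC[Si](C)(C)C)c(I)n1
F9 | step 4 | 2,4-dibromo-N,N-dimethyl-1H-imidazole-1-sulfonamide | CN(C)S(=O)(=O)n1cc(Br)nc1Br
F10 | step 4 | N,N-dimethyl-2,4-bis[(triethylsilyl)ethynyl]-1H-imidazole-1-sulfonamide | CC[Si](CC)(CC)C#Cc1cn(S(=O)(=O)N(C)C)c(C#C[Si](CC)(CC)CC)n1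
F11 | step 4 | 2,4-bis[6-bromo-2-(triethylsilyl)-1H-indol-3-yl]-N,N-dimethyl-1H-imidazole-1-sulfonamide | CC[Si](CC)(CC)c1[nH]c2cc(Br)ccc2c1-c1cn(S(=O)(=O)N(C)C)c(-c2c([Si](CC)(CC)CC)[nH]c3cc(Br)ccc23)n1
A1 | direct plan | 6-bromo-1H-indole | Brc1ccc2cc[nH]c2c1
A2 | direct plan | 2-(6-bromo-1H-indol-3-yl)-2-oxoacetyl chloride | O=C(Cl)C(=O)c1c[nH]c2cc(Br)ccc12
A3 | direct plan | 2-(6-bromo-1H-indol-3-yl)-2-oxoacetaldehyde | O=CC(=O)c1c[nH]c2cc(Br)ccc12
A4 | direct plan | 6-bromo-1H-indole-3-carbaldehyde | O=Cc1c[nH]c2cc(Br)ccc12
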